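# Proposed total synthesis of the target

## Analysis of the target

The target is a trans-fused bicyclo[5.3.0]decane (daucane). Its cyclopentane (C1–C5) carries the quaternary C1 (C15 methyl) and the tertiary carbinol C4 (isopropyl). Its cycloheptane (C1, C5–C10) carries the C6 angelate, the C8–C9 epoxide with the C14 methyl on C8, and the C10 hydroxyl. There are seven stereocentres (C1, C4, C5, C6, C8, C9, C10). H-5, the C6 oxygen, the epoxide oxygen and the C10 hydroxyl all lie on the α face, opposite the C15 methyl; the C4 hydroxyl is β (syn to C15) and forms an anti-1,3-diol with the C6 oxygen.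

The sensitive groups are the angelate (Z to E isomerisation by acid, base or reversible conjugate addition), the syn epoxy alcohol, and any intermediate with a C6 carbonyl β,γ to the epoxide (eliminative opening). The main difficulties are the trans ring fusion at a quaternary centre and the C10 α-hydroxyl, which is contra-steric for hydride reduction of a C10 ketone (hydride would enter anti to C15) but matched for electrophilic oxidation of a C9=C10 alkene.

The feature that invites the chosen move: C6 and C10, the two oxygenated ring carbons flanking the C1–C5 fusion, make the seven-membered ring a masked cyclohepta-1,4-diene (C5=C6, C9=C10) with C1 as the doubly allylic carbon and C7–C8 as the saturated pair. This is the retron of a cis-divinylcyclopropane rearrangement, and the C4 carbonyl next to C5 is the acceptor a metal carbene needs.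

## Retrosynthetic reasoning

**Epoxide last (24 from 23).** The C8–C9 epoxide is removed first because it tolerates neither a C6 ketone nor nucleophiles. The forward step is a hydroxyl-directed epoxidation of the C8=C9 alkene of 23, in which the C10 α-hydroxyl delivers oxygen to the α face.

**C10 oxygen by 1,3-transposition (23 from 20 from 19).** The allylic alcohol of 23 is traced to the C9=C10 alkene of 19. A peracid should attack anti to the axial C15 methyl (epoxide 20). A selenide nucleophile then opens at C9, away from the neopentylic C10, and selenoxide syn-elimination uses the β-hydrogen on C8. This places oxygen at C10 on the α face without a hydride reduction, and it consumes the temporary C8 stereocentre.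

**Ester and anti-diol (19 from 16 from 15, with 17).** The angelate is attached to the only secondary hydroxyl of diol 16 through the mixed anhydride 18. The C6 carbinol comes from ketol 15 by hydride delivered internally from the C4 hydroxyl, which gives the anti-1,3-diol and therefore the 6α configuration.

**Ketol (15 from 13 from 12).** The C4 carbinol is cut at the C4–isopropyl bond: an isopropyl nucleophile adds to the C4 carbonyl of the vinylogous silyl ester 12. Fluoride then unmasks the C6 ketone through enolate 14, and C5 is set by protonation under thermodynamic control (C6 anti to isopropyl, hydroxyl hydrogen-bonded to the ketone).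

**Key disconnection (12 from 10 through 11).** The C1–C5 ring-fusion bond and the C7–C8 bond are cut. Forward, the carbene from 10 adds to the C1=C10 alkene and closes the cyclopentanone as bicyclo[3.1.0]hexanone 11. The cis-divinylcyclopropane then rearranges, breaking C5–C10 and forming C7–C8, which closes the seven-membered ring. One operation turns an acyclic chain into the whole bicyclic skeleton with the quaternary C1 and places oxygen at C6 and unsaturation at C9=C10. Cutting here rather than at C8=C9 or C4–C5 moves all ring construction into one catalytic, enantioselective step.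

**Precursor (10 from 9 from 8 from 5 and 6; 5 from 1 and 2).** The diazo trienone 10 is made by enol silylation of diazo diketone 9, itself from diketone 8 by diazo transfer. Diketone 8 is the product of terminal alkylation of the dianion 7 of 6 with dienyl bromide 5. Bromide 5 comes from 1 and 2 by olefination, reduction and bromination, which fixes the E geometry that later makes the cyclopropane cis-divinyl.

## Alternatives that were turned down

**Alternative 1: ring-closing metathesis (textbook).** Cut C8=C9. The forward key step is metathesis of the bis-alkenyl cyclopentane A2 with the second-generation Grubbs catalyst, followed by directed epoxidation. A2 would come from the ring-contracted terpinen-4-ol enal A1 (ozonolysis and aldol condensation), which supplies C4 with its isopropyl and hydroxyl. It was turned down for three reasons: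
- In A1 the C4 centre directs conjugate addition at C1 anti to the isopropyl group, so a C10 branch enters cis to the hydroxyl, giving the wrong C1 epimer. The natural configuration needs the methyl added last to a C10-functionalised analogue that costs several extra steps.
- The C6 and C10 carbinols would be made by additions to aldehydes beside quaternary or fully substituted carbons with no reliable control.
- The metathesis sets no stereocentre, and the count exceeds 18 steps.

**Alternative 2: type 2 intramolecular Diels–Alder, then cleavage and aldol.** Cut C1–C5 and C2–C3 of a bridged precursor. Trienone A3 would give the bridgehead alkene A4 (bicyclo[4.3.1]decadienone); ozonolysis of C4=C6 gives trione A5, and an aldol between C5 and C4 closes the cyclopentane. It was turned down for four reasons: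
- A5 can enolise at C3, C5, C7 and C9. The C3 enolate adding to C6 gives a bridged ketol in a ring size as good as the desired one, so regiochemistry and the C4/C5 configuration rest on an unknown equilibrium.
- C7 lies between the C6 carbonyl and the C8=C9 alkene, so conjugation migrates, and the 8,9-epoxide cannot be carried through (β,γ-epoxy ketone).
- An enantioselective version of this cycloaddition with an α-substituted enone lacks close precedent.
- The sequence needs at least 16 steps.

**Alternative 3: decalin to hydroazulene 1,2-shift.** Cut C1–C5 and reconnect C1–C6. From the Wieland–Miescher ketone A6, isopropyl addition, dihydroxylation of C5=C6 and sulfonylation would give the cis-decalin A7. Migration of C1 from C6 to C5, with the C6 hydroxyl becoming the ketone, would give the ketol skeleton stereospecifically. It was turned down for four reasons: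
- A trans-fused product requires a cis-decalin in which the C5 sulfonate and the C6 hydroxyl are both syn to the angular methyl, so the osmylation must occur on the hindered face.
- The C4 carbinol can push the C3–C4 bond instead, which is equally antiperiplanar, giving a hydrindane.
- A6 lacks the C14 methyl and the C8=C9 unsaturation (about four more steps).
- The C10 ketone would reduce to the 10β-alcohol.

Key step: step 7

## Remarks on assumptions

- Locants in descriptive names follow daucane numbering (C1 quaternary, C4 carbinol, C5 ring-fusion CH, C6–C10 around the seven-membered ring). α is the face of H-5 and β the face of the C15 methyl.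
- The sense of induction of Rh2(PTAD)4 in step 7 is to be established on the first run. Whichever antipode of the catalyst gives the enantiomer drawn is used.

## Steps

Step 1
Reactants: 1 (E)-but-2-enal; 2 ethyl 2-(triphenylphosphoranylidene)propanoate
Product: 3 ethyl (2E,4E)-2-methylhexa-2,4-dienoate
Conditions: CH2Cl2, 23 °C to reflux
Reagents that add atoms: none
Why: Wittig olefination with a stabilised ylide should be E-selective and fixes the trisubstituted alkene (later C1=C10) whose geometry makes the cyclopropane of step 7 cis-divinyl.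

Step 2
Reactants: 3 ethyl (2E,4E)-2-methylhexa-2,4-dienoate
Product: 4 (2E,4E)-2-methylhexa-2,4-dien-1-ol
Conditions: i-Bu2AlH (2.2 equiv), CH2Cl2, −78 to 0 °C; aq. potassium sodium tartrate
Reagents that add atoms: none
Why: 1,2-Reduction of the conjugated ester by the aluminium hydride should leave both alkenes and their geometry untouched.

Step 3
Reactants: 4 (2E,4E)-2-methylhexa-2,4-dien-1-ol
Product: 5 (2E,4E)-1-bromo-2-methylhexa-2,4-diene
Conditions: PBr3 (0.4 equiv), Et2O, −10 °C; used crude
Reagents that add atoms: phosphorus tribromide, BrP(Br)Br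
Why: Bromination of the primary allylic alcohol; the primary, fully conjugated bromide is also the thermodynamic allylic isomer, so position and geometry should be retained.

Step 4
Reactants: 5 (2E,4E)-1-bromo-2-methylhexa-2,4-diene; 6 pentane-2,4-dione
Product: 8 (7E,9E)-7-methylundeca-7,9-diene-2,4-dione, via acetylacetone dianion 7 (not isolated)
Conditions: 6, NaH, THF, 0 °C; n-BuLi, 0 °C; then 5, 0 to 23 °C; aq. HCl
Reagents that add atoms: none
Why: Hauser dianion alkylation: the terminal carbanion of 7 is the most nucleophilic site and should displace the primary allylic bromide by SN2, forming the C2–C3 bond of the tether.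

Step 5
Reactants: 8 (7E,9E)-7-methylundeca-7,9-diene-2,4-dione
Product: 9 (7E,9E)-3-diazo-7-methylundeca-7,9-diene-2,4-dione
Conditions: 4-acetamidobenzenesulfonyl azide, Et3N, MeCN, 0 to 23 °C
Reagents that add atoms: 4-acetamidobenzenesulfonyl azide, CC(=O)Nc1ccc(cc1)S(=O)(=O)N=[N+]=[N-]
Why: Regitz diazo transfer to the doubly activated methylene of a 1,3-diketone is general and tolerates the diene.

Step 6
Reactants: 9 (7E,9E)-3-diazo-7-methylundeca-7,9-diene-2,4-dione
Product: 10 (7E,9E)-2-[(tert-butyldimethylsilyl)oxy]-3-diazo-7-methylundeca-1,7,9-trien-4-one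
Conditions: TBSOTf, Et3N, CH2Cl2, −78 to 0 °C; used at once
Reagents that add atoms: tert-butyldimethylsilyl trifluoromethanesulfonate, CC(C)(C)[Si](C)(C)OS(=O)(=O)C(F)(F)F
Why: Soft enolisation and O-silylation of a diazo 1,3-dicarbonyl compound gives the siloxyvinyl diazo ketone; the amine should remove the proton of the less hindered acetyl methyl in preference to the C3 methylene.

Step 7
Reactants: 10 (7E,9E)-2-[(tert-butyldimethylsilyl)oxy]-3-diazo-7-methylundeca-1,7,9-trien-4-one
Product: 12 (3aR,6R)-8-[(tert-butyldimethylsilyl)oxy]-3a,6-dimethyl-3,3a,6,7-tetrahydroazulen-1(2H)-one, via cis-divinylcyclopropane 11 (not isolated)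
Conditions: Rh2(PTAD)4 (dirhodium tetrakis[(1-adamantyl)(N-phthalimido)acetate], 1 mol %, whichever enantiomer leads to 12), hexanes, −20 to 23 °C; then PhMe, 80 °C
Reagents that add atoms: none
Why: Loss of N2 gives a rhodium vinylcarbene (vinyl donor, C4 acyl acceptor) that adds to the proximal C1=C10 alkene; the three-atom tether allows only this alkene to be reached and the cyclopentanone closes in the exo mode as bicyclo[3.1.0]hexan-2-one 11. The addition is stereospecific, so the E alkene places the propenyl group on C10 cis to the siloxyvinyl group on C5, which is the cis-divinyl arrangement. The [3,3] shift then proceeds through the boat transition state, breaks the donor–acceptor-weakened C5–C10 bond and forms C7–C8, closing the seven-membered ring by sigmatropic ring expansion. The closest known reaction type is the tandem cyclopropanation/Cope rearrangement (formal [4+3] cycloaddition) of vinyl diazo carbonyl compounds with dienes under dirhodium carboxylate catalysis, known in intramolecular and enantioselective forms. C1 is set by the chiral catalyst through the face of the alkene that the carbene attacks. C8 is set by the E geometry of the propenyl terminus in the boat transition state, which puts the C14 methyl outward and therefore trans to the C15 methyl (C8–H β). The step needs site selectivity (tether length), enantioselectivity (catalyst) and a rearrangement faster than homodienyl hydrogen shift; the acyl and siloxy substituents on the breaking bond should secure the last.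

Step 8
Reactants: 12 (3aR,6R)-8-[(tert-butyldimethylsilyl)oxy]-3a,6-dimethyl-3,3a,6,7-tetrahydroazulen-1(2H)-one
Product: 13 (1R,3aR,6R)-8-[(tert-butyldimethylsilyl)oxy]-3a,6-dimethyl-1-(propan-2-yl)-1,2,3,3a,6,7-hexahydroazulen-1-ol
Conditions: i-PrMgCl, CeCl3, THF, −78 °C; aq. NH4Cl
Reagents that add atoms: isopropylmagnesium chloride, CC(C)[Mg]Cl
Why: Organocerium 1,2-addition to the carbonyl of a vinylogous ester (first stage of a Stork–Danheiser sequence) avoids enolisation at C3; attack anti to the C15 methyl (α face) should give the 4β-hydroxyl with the isopropyl group α.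

Step 9
Reactants: 13 (1R,3aR,6R)-8-[(tert-butyldimethylsilyl)oxy]-3a,6-dimethyl-1-(propan-2-yl)-1,2,3,3a,6,7-hexahydroazulen-1-ol
Product: 15 (3R,3aR,6R,8aR)-3-hydroxy-6,8a-dimethyl-3-(propan-2-yl)-2,3,3a,5,6,8a-hexahydroazulen-4(1H)-one, via tetrabutylammonium enolate 14 (not isolated)
Conditions: Bu4NF, AcOH, THF, −20 to 0 °C
Reagents that add atoms: none
Why: Fluoride cleaves the enol silyl ether without acid, so the tertiary allylic alcohol cannot ionise, and enolate 14 is protonated at C5; the trans-fused ketol (C6 anti to the isopropyl group, hydroxyl hydrogen-bonded to the C6 carbonyl) should be favoured and is reached by enolisation under the buffered conditions.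

Step 10
Reactants: 15 (3R,3aR,6R,8aR)-3-hydroxy-6,8a-dimethyl-3-(propan-2-yl)-2,3,3a,5,6,8a-hexahydroazulen-4(1H)-one
Product: 16 (3R,3aS,4S,6R,8aR)-6,8a-dimethyl-3-(propan-2-yl)-1,2,3,3a,4,5,6,8a-octahydroazulene-3,4-diol
Conditions: Me4NBH(OAc)3, MeCN/AcOH, −30 °C
Reagents that add atoms: none
Why: Evans–Saksena reduction: the C4 hydroxyl binds boron and delivers hydride to the β face of the C6 ketone, which should give the anti-1,3-diol with the 6α-hydroxyl that an external hydride would not give.

Step 11
Reactants: 16 (3R,3aS,4S,6R,8aR)-6,8a-dimethyl-3-(propan-2-yl)-1,2,3,3a,4,5,6,8a-octahydroazulene-3,4-diol; 17 (2Z)-2-methylbut-2-enoic acid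
Product: 19 (3R,3aS,4S,6R,8aR)-3-hydroxy-6,8a-dimethyl-3-(propan-2-yl)-1,2,3,3a,4,5,6,8a-octahydroazulen-4-yl (2Z)-2-methylbut-2-enoate, via mixed anhydride 18 (not isolated)
Conditions: 17, 2,4,6-Cl3C6H2COCl, Et3N, PhMe, 23 °C; then 16, 80 °C
Reagents that add atoms: none
Why: Yamaguchi-type acylation through the trichlorobenzoic mixed anhydride, run without a nucleophilic amine catalyst, should keep the Z geometry; only the secondary C6 hydroxyl is acylated, the tertiary C4 hydroxyl being inert.

Step 12
Reactants: 19 (3R,3aS,4S,6R,8aR)-3-hydroxy-6,8a-dimethyl-3-(propan-2-yl)-1,2,3,3a,4,5,6,8a-octahydroazulen-4-yl (2Z)-2-methylbut-2-enoate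
Product: 20 9α,10α-epoxide of 19 (6α-angeloyloxy-9α,10α-epoxy-8βH-daucan-4β-ol)
Conditions: mCPBA, NaHCO3, CH2Cl2, 0 °C
Reagents that add atoms: 3-chloroperoxybenzoic acid, OOC(=O)c1cccc(Cl)c1
Why: Prilezhaev epoxidation of the only electron-rich alkene (C9=C10; the angelate is electron-poor); attack anti to the pseudo-axial C15 methyl on the adjacent C1 should give the α-epoxide.

Step 13
Reactants: 20 9α,10α-epoxide of 19
Product: 23 (3R,3aS,4S,8R,8aS)-3,8-dihydroxy-6,8a-dimethyl-3-(propan-2-yl)-1,2,3,3a,4,5,8,8a-octahydroazulen-4-yl (2Z)-2-methylbut-2-enoate, via hydroxy selenide 21 (not isolated), via selenoxide 22 (not isolated)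
Conditions: PhSeSePh, NaBH4, EtOH, 0 to 40 °C; then THF, 30% H2O2, 0 to 23 °C
Reagents that add atoms: diphenyl diselenide, c1ccccc1[Se][Se]c1ccccc1 (PhSe enters 21 and 22 and leaves again); hydrogen peroxide, OO (its oxygen enters 22 and leaves again)
Why: Sharpless–Lauer transposition: the selenolate opens the epoxide at C9, away from the neopentylic C10, with inversion (9β-selenide, 10α-hydroxyl); the selenoxide eliminates syn toward the β-hydrogen on C8 and away from the carbinol, giving the C8=C9 alkene and keeping the C10 α-oxygen.

Step 14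
Reactants: 23 (3R,3aS,4S,8R,8aS)-3,8-dihydroxy-6,8a-dimethyl-3-(propan-2-yl)-1,2,3,3a,4,5,8,8a-octahydroazulen-4-yl (2Z)-2-methylbut-2-enoate
Product: 24 6α-angeloyloxy-8α,9α-epoxy-trans-daucane-4β,10α-diol
Conditions: VO(acac)2 (5 mol %), t-BuOOH, CH2Cl2, 0 to 23 °C
Reagents that add atoms: tert-butyl hydroperoxide, CC(C)(C)OO
Why: Vanadium-catalysed hydroxyl-directed epoxidation of the cyclic allylic alcohol delivers oxygen syn to the C10 α-hydroxyl, setting C8 and C9; the electron-poor angelate alkene should not react.

## Compound list

1 | (E)-but-2-enal | C/C=C/C=O | starting material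
2 | ethyl 2-(triphenylphosphoranylidene)propanoate | CCOC(=O)C(C)=P(c1ccccc1)(c1ccccc1)c1ccccc1 | starting material
3 | ethyl (2E,4E)-2-methylhexa-2,4-dienoate | C/C=C/C=C(\C)C(=O)OCC | intermediate
4 | (2E,4E)-2-methylhexa-2,4-dien-1-ol | C/C=C/C=C(\C)CO | intermediate
5 | (2E,4E)-1-bromo-2-methylhexa-2,4-diene | C/C=C/C=C(\C)CBr | intermediate
6 | pentane-2,4-dione | CC(=O)CC(C)=O | starting material
7 | acetylacetone dianion, lithium sodium salt | [Na+].[Li+].[O-]C(C)=CC([O-])=C | intermediate
8 | (7E,9E)-7-methylundeca-7,9-diene-2,4-dione | CC(=O)CC(=O)CC/C(C)=C/C=C/C | intermediate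
9 | (7E,9E)-3-diazo-7-methylundeca-7,9-diene-2,4-dione | CC(=O)C(=[N+]=[N-])C(=O)CC/C(C)=C/C=C/C | intermediate
10 | (7E,9E)-2-[(tert-butyldimethylsilyl)oxy]-3-diazo-7-methylundeca-1,7,9-trien-4-one | C=C(O[Si](C)(C)C(C)(C)C)C(=[N+]=[N-])C(=O)CC/C(C)=C/C=C/C | intermediate
11 | (1S,5R,6R)-1-{1-[(tert-butyldimethylsilyl)oxy]ethenyl}-5-methyl-6-[(1E)-prop-1-en-1-yl]bicyclo[3.1.0]hexan-2-one | C=C(O[Si](C)(C)C(C)(C)C)[C@@]12C(=O)CC[C@]1(C)[C@H]2/C=C/C | intermediate
12 | (3aR,6R)-8-[(tert-butyldimethylsilyl)oxy]-3a,6-dimethyl-3,3a,6,7-tetrahydroazulen-1(2H)-one | C[Si](C)(C(C)(C)C)OC=1C[C@@H](C)C=C[C@@]2(C)CCC(=O)C=12 | intermediate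
13 | (1R,3aR,6R)-8-[(tert-butyldimethylsilyl)oxy]-3a,6-dimethyl-1-(propan-2-yl)-1,2,3,3a,6,7-hexahydroazulen-1-ol | C[Si](C)(C(C)(C)C)OC=1C[C@@H](C)C=C[C@@]2(C)CC[C@@](O)(C(C)C)C=12 | intermediate
14 | tetrabutylammonium (1R,3aR,6R)-1-hydroxy-3a,6-dimethyl-1-(propan-2-yl)-1,2,3,3a,6,7-hexahydroazulen-8-olate | CCCC[N+](CCCC)(CCCC)CCCC.[O-]C=1C[C@@H](C)C=C[C@@]2(C)CC[C@@](O)(C(C)C)C=12 | intermediate
15 | (3R,3aR,6R,8aR)-3-hydroxy-6,8a-dimethyl-3-(propan-2-yl)-2,3,3a,5,6,8a-hexahydroazulen-4(1H)-one | O=C1C[C@@H](C)C=C[C@@]2(C)CC[C@@](O)(C(C)C)[C@H]12 | intermediate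
16 | (3R,3aS,4S,6R,8aR)-6,8a-dimethyl-3-(propan-2-yl)-1,2,3,3a,4,5,6,8a-octahydroazulene-3,4-diol | O[C@H]1C[C@@H](C)C=C[C@@]2(C)CC[C@@](O)(C(C)C)[C@H]12 | intermediate
17 | (2Z)-2-methylbut-2-enoic acid (angelic acid) | C/C=C(/C)C(=O)O | starting material
18 | (2Z)-2-methylbut-2-enoic 2,4,6-trichlorobenzoic anhydride | C/C=C(/C)C(=O)OC(=O)c1c(Cl)cc(Cl)cc1Cl | intermediate
19 | (3R,3aS,4S,6R,8aR)-3-hydroxy-6,8a-dimethyl-3-(propan-2-yl)-1,2,3,3a,4,5,6,8a-octahydroazulen-4-yl (2Z)-2-methylbut-2-enoate | C/C=C(/C)C(=O)O[C@H]1C[C@@H](C)C=C[C@@]2(C)CC[C@@](O)(C(C)C)[C@H]12 | intermediate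
20 | 6α-angeloyloxy-9α,10α-epoxy-8βH-daucan-4β-ol (9α,10α-epoxide of 19) | C/C=C(/C)C(=O)O[C@H]1C[C@@H](C)[C@H]2O[C@H]2[C@@]3(C)CC[C@@](O)(C(C)C)[C@H]13 | intermediate
21 | 6α-angeloyloxy-9β-(phenylselanyl)-8βH-daucane-4β,10α-diol | C/C=C(/C)C(=O)O[C@H]1C[C@@H](C)[C@H]([Se]c2ccccc2)[C@@H](O)[C@@]3(C)CC[C@@](O)(C(C)C)[C@H]13 | intermediate
22 | selenoxide of 21 (9β-phenylseleninyl) | C/C=C(/C)C(=O)O[C@H]1C[C@@H](C)[C@H]([Se](=O)c2ccccc2)[C@@H](O)[C@@]3(C)CC[C@@](O)(C(C)C)[C@H]13 | intermediate
23 | (3R,3aS,4S,8R,8aS)-3,8-dihydroxy-6,8a-dimethyl-3-(propan-2-yl)-1,2,3,3a,4,5,8,8a-octahydroazulen-4-yl (2Z)-2-methylbut-2-enoate | C/C=C(/C)C(=O)O[C@H]1CC(C)=C[C@@H](O)[C@@]2(C)CC[C@@](O)(C(C)C)[C@H]12 | intermediate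
24 | 6α-angeloyloxy-8α,9α-epoxy-trans-daucane-4β,10α-diol | C/C=C(/C)C(=O)O[C@H]1C[C@@]2(C)O[C@H]2[C@@H](O)[C@@]2(C)CC[C@@](O)(C(C)C)[C@H]12 | target

## Step count and least certain steps

Total step count: 14. Longest linear sequence: 14 steps (1 to 24); compounds 2, 6 and 17 are commercial partners.

**Step 7 (key step).** Two processes are most likely to fail. The chiral dirhodium carboxylate may give insufficient asymmetric induction with an acyl rather than an ester acceptor. The sigmatropic shift may also be slow, because the C15 methyl on the cyclopropane is syn to both vinyl groups, which would let homodienyl hydrogen shift or carbene side reactions compete. The fallback decouples the two events. It sets out from 9: intramolecular cyclopropanation of this acceptor/acceptor diazo diketone with Cu(MeCN)4PF6 and (S,S)-tert-butyl-bis(oxazoline) should give (1S,5R,6R)-1-acetyl-5-methyl-6-[(1E)-prop-1-en-1-yl]bicyclo[3.1.0]hexan-2-one F3. Enol silylation with TBSOTf and Et3N in warm toluene then equilibrates the enol silyl ethers, and only the acetyl-derived one (11) can rearrange, so the mixture should drain to 12, where the fallback rejoins the route.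

**Step 6.** Enolisation may compete at the C3 methylene and give the regioisomeric enol silyl ether. The fallback removes the choice. It sets out from 6 and 5: diazo transfer to 6 gives the symmetrical 3-diazopentane-2,4-dione F1; monosilylation (TBSOTf, Et3N) gives 4-[(tert-butyldimethylsilyl)oxy]-3-diazopent-4-en-2-one F2. Its only remaining enolisable position is deprotonated with LiN(SiMe3)2 at −78 °C and alkylated with 5, returning at 10.

**Step 8.** The two faces of the C4 carbonyl differ only through the 1,3-related substituents on C1 (C15 methyl against the C10 vinylic carbon), so facial selectivity may be modest. The fallback replaces kinetic control by thermodynamic control. It sets out from 12: addition and desilylation as in steps 8 and 9 would give 15 together with its C4 epimer (3S,3aR,6R,8aR)-3-hydroxy-6,8a-dimethyl-3-(propan-2-yl)-2,3,3a,5,6,8a-hexahydroazulen-4(1H)-one F4. The mixture is treated with catalytic KOt-Bu in THF, so that retro-aldol opening to (3S,6R)-3,6-dimethyl-3-(4-methyl-3-oxopentyl)cyclohept-4-en-1-one F5 and re-closure should accumulate the more stable isomer (isopropyl anti to the C15 methyl, hydroxyl hydrogen-bonded to the C6 ketone), returning at 15.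

**Step 12.** The peracid may attack both faces, since the α face carries the C14 methyl on C8 and the β face the C15 methyl on C1. The fallback uses hydroxyl direction. It sets out from 16: VO(acac)2 and t-BuOOH, directed by the transannular C6 α-hydroxyl, should give 9α,10α-epoxy-8βH-daucane-4β,6α-diol F6, which is acylated with 18 as in step 11 and returns at 20.

**Step 13.** Reversible conjugate addition of the selenolate to the angelate may isomerise it to the tiglate or cleave the ester. The fallback moves the selenium chemistry before the acylation. It sets out from 16 and passes through F6 (as above). Selenolate opening gives 9β-(phenylselanyl)-8βH-daucane-4β,6α,10α-triol F7; oxidation gives its selenoxide F8, and elimination gives dauc-8-ene-4β,6α,10α-triol F9. F9 is acylated with 18 at the C6 hydroxyl, which is less hindered than the neopentylic C10 hydroxyl beside the quaternary C1, and returns at 23.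

## Further compounds

F1 | step 6 | 3-diazopentane-2,4-dione | CC(=O)C(=[N+]=[N-])C(C)=O
F2 | step 6 | 4-[(tert-butyldimethylsilyl)oxy]-3-diazopent-4-en-2-one | C=C(O[Si](C)(C)C(C)(C)C)C(=[N+]=[N-])C(C)=O
F3 | step 7 | (1S,5R,6R)-1-acetyl-5-methyl-6-[(1E)-prop-1-en-1-yl]bicyclo[3.1.0]hexan-2-one | CC(=O)[C@@]12C(=O)CC[C@]1(C)[C@H]2/C=C/C
F4 | step 8 | (3S,3aR,6R,8aR)-3-hydroxy-6,8a-dimethyl-3-(propan-2-yl)-2,3,3a,5,6,8a-hexahydroazulen-4(1H)-one | O=C1C[C@@H](C)C=C[C@@]2(C)CC[C@](O)(C(C)C)[C@H]12
F5 | step 8 | (3S,6R)-3,6-dimethyl-3-(4-methyl-3-oxopentyl)cyclohept-4-en-1-one | O=C1C[C@@H](C)C=C[C@@](C)(CCC(=O)C(C)C)C1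
F6 | step 12 | 9α,10α-epoxy-8βH-daucane-4β,6α-diol | O[C@H]1C[C@@H](C)[C@H]2O[C@H]2[C@@]3(C)CC[C@@](O)(C(C)C)[C@H]13
F7 | step 13 | 9β-(phenylselanyl)-8βH-daucane-4β,6α,10α-triol | O[C@H]1C[C@@H](C)[C@H]([Se]c2ccccc2)[C@@H](O)[C@@]3(C)CC[C@@](O)(C(C)C)[C@H]13
F8 | step 13 | 9β-(phenylseleninyl)-8βH-daucane-4β,6α,10α-triol | O[C@H]1C[C@@H](C)[C@H]([Se](=O)c2ccccc2)[C@@H](O)[C@@]3(C)CC[C@@](O)(C(C)C)[C@H]13
F9 | step 13 | dauc-8-ene-4β,6α,10α-triol | O[C@H]1CC(C)=C[C@@H](O)[C@@]2(C)CC[C@@](O)(C(C)C)[C@H]12
A1 | alternative 1 | (5R)-5-hydroxy-2-methyl-5-(propan-2-yl)cyclopent-1-ene-1-carbaldehyde | O=CC1=C(C)CC[C@@]1(O)C(C)C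
A2 | alternative 1 | bis-alkenyl cyclopentane triol (C10 vinyl carbinol, C6 methallyl carbinol) | C=C[C@@H](O)[C@@]1(C)CC[C@@](O)(C(C)C)[C@@H]1[C@@H](O)CC(C)=C
A3 | alternative 2 | (4Z)-2,5-dimethyl-7-methylidene-8-(propan-2-yl)nona-1,4,8-trien-3-one | C=C(C)C(=O)/C=C(C)\CC(=C)C(=C)C(C)C
A4 | alternative 2 | 1,4-dimethyl-7-(propan-2-yl)bicyclo[4.3.1]deca-3,6-dien-2-one | O=C1C=C(C)CC2=C(C(C)C)CC[C@@]1(C)C2
A5 | alternative 2 | 3,7-dimethyl-7-(4-methyl-3-oxopentyl)cyclohept-2-ene-1,5-dione | O=C1C=C(C)CC(=O)C[C@]1(C)CCC(=O)C(C)C
A6 | alternative 3 | (S)-Wieland–Miescher ketone | C[C@]12CCC(=O)C=C1CCCC2=O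
A7 | alternative 3 | cis-decalin 4β,6β-diol 5β-methanesulfonate (4α-isopropyl, 1β-methyl, 10-oxo; daucane locants) | O=C1CCC[C@]2(O)[C@@H](OS(C)(=O)=O)[C@](O)(C(C)C)CC[C@]12C
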